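A gap of 6 percentage points separates target from isomer of the product at 60.0 min in Wednesday's run, against a scatter of 0.5 points. That run is the very flask asked about, followed so far.

| flask | starting material | partner | remark | time |
|---|---|---|---|---|
| Wednesday's | 0.010 M | 0.012 M | the very flask that is asked about, followed so far |  |
| flask | 0.010 M | 0.0120 M |  | 5.0 h |
Wednesday's run (percent of the starting material charged)

| time / min | isomer of the product / % | target / % |
|---|---|---|
| 5.00 | 0.2 | 1.9 |
| 8.00 | 0.6 | 3.0 |
| 12.0 | 1.1 | 2.8 |
| 20.0 | 2.7 | 4.6 |
| 40.0 | 4.3 | 9.1 |
| 60.0 | 6.4 | 12.4 |

(scatter of a reading: 0.5 percentage points)
- the analysis behind the earlier runs scatters by 0.5 percentage points, standard deviation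
- a reading or a percentage of target counts all its forms, free or not
1. ratio of isomer of the product to target at 6.0 min
2. ratio of isomer of the product to target at 40 min
3. ratio of isomer of the product to target at 5.0 h
4. which of isomer of the product and target there is more of at 5.0 h

I turn the question round. For isomer of the product to lead at 5.0 h, its ratio to target has to pass 1 at that time, the symmetric case in which the two products stand level. I define the split, a selectivity factor, as isomer of the product summed over the readings from 20.0 min on, divided by target summed over the same readings: 0.513. This reading stands under parity, and parity asks for a rise by a factor of 1.95. At 8.00 min the split predicts 1.54% of isomer of the product and the reading is 0.6%, a difference of 0.94 points, which I do not take as proof of a delay. My own reckoning assumes no such rise by 5.0 h and puts the ratio near the split at all three asked times, with target ahead.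

The forecast gives 0.2 at 6.0 min, 0.49 at 40 min and 0.55 at 5.0 h, with target ahead. It parts from my reckoning at the early time, where it reads that the “isomer shows a lag of a few minutes”.

The flask gives 0.514, 0.520 and 0.570, with target ahead, at 27.7% against 15.8% of isomer of the product. Its steps are these:

    starting material + partner ⇌ target (K = 200 M⁻¹, k = 0.00370 M⁻¹ s⁻¹)
    starting material + partner ⇌ isomer of the product (K = 210 M⁻¹, k = 0.00190 M⁻¹ s⁻¹)
    partner → decomposed reagent (k = 2.90 × 10⁻⁵ s⁻¹)
    crystals ⇌ target, rate k4*(cs4 - [target]) while solid is left; crystals form when [target] > cs4 (solubility = 7.20 mM, k = 0.00340 s⁻¹)

The split times that target gives 14.2% of isomer of the product, under the 15.8% found. The largest single effect on this ratio is the time allowed: with the limit of 5.0 h taken away and the same flask run on to 50.0 h, the ratio stands at 1.19, above parity. The neighbour charged with 0.048 M of partner holds 55.7% of target, so the split predicts 28.6% of isomer of the product, and it holds 32.3%.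

(Readings and results were computed with constants of no real substance, and the scatter is random.)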